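## Retrosynthetic overview

1. The methyl acrylate is made last from a C1 isopropenyl group (allylic oxidation, then oxidation and methylation), after C5 acetylation and reagent-controlled epoxidation of the C12=C13 alkene of a macrocyclic 4,5,8-triol diene.
2. The C5 carbinol comes from the C5 ketone of a tertiary α-ketol. Key disconnection C4–C5: a carbene-generated acyl-anion equivalent at the C5 aldehyde carbon adds to the C4 methyl ketone, joining two carbonyl carbons and closing the 14-membered ring in the same step.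
3. The acyclic keto aldehyde (stored as its lactol) comes from cross-metathesis at C9=C10 of a linalool-derived vinyl lactol (C5–C9, C8 stereocentre) with a limonene-derived 1,4-diene ketone (C10–C14 and C1–C4, C1 stereocentre).
4. The diene ketone comes from limonene oxide by oxidative ring cleavage, E-selective Wittig olefination (C12=C13) and allyl–vinyl coupling (C10–C11).
5. Ring order: 14-membered carbocycle first (step 8), oxirane second (step 10); the lactol ring only carries the C5 aldehyde temporarily.

Assumption: all macrocycles are named with cembrane-style locants (C1 = ring carbon bearing the three-carbon side chain, C4 = first methyl carbinol, C5 = acetoxy carbon, C8 = second methyl carbinol, C9=C10, C12–C13 = oxirane, C14), not lowest-locant rules.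

Assumption: (S)-(+)-linalool, (+)-limonene oxide and both mirror-image forms of the triazolium salt and of the Shi ketone are bought; the triazolium salt used is defined as the form that gives the (4R) ketol, with the sense checked in the first run.

## Route

Step 1
Reactants: 1 (4R)-1-methyl-4-(prop-1-en-2-yl)-7-oxabicyclo[4.1.0]heptane ((+)-limonene oxide, cis/trans mixture)
Product: 3 (3R)-6-oxo-3-(prop-1-en-2-yl)heptanal, via limonene-1,2-diol 2 (not isolated)
Conditions: H5IO6 (1.1 equiv), THF/H2O, 0 °C to rt
Reagents that add atoms: water, O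
Why: Acid-promoted epoxide hydrolysis followed by periodate glycol cleavage in one pot (both epoxide diastereomers converge) opens the ring to the future C4 methyl ketone and C13 aldehyde and leaves the chiral-pool C1 stereocentre untouched.

Step 2
Reactants: 3 (3R)-6-oxo-3-(prop-1-en-2-yl)heptanal; 4 2-(triphenyl-λ5-phosphanylidene)propanal
Product: 5 (2E,5R)-2-methyl-8-oxo-5-(prop-1-en-2-yl)non-2-enal
Conditions: toluene, 90 °C
Reagents that add atoms: none
Why: Wittig olefination with a formyl-stabilised ylide reacts only with the aldehyde (the methyl ketone is inert) and gives the E-trisubstituted C12=C13 alkene.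

Step 3
Reactants: 5 (2E,5R)-2-methyl-8-oxo-5-(prop-1-en-2-yl)non-2-enal
Product: 6 (5R,7E)-9-hydroxy-8-methyl-5-(prop-1-en-2-yl)non-7-en-2-one
Conditions: NaBH4 (0.3 equiv), EtOH/CH2Cl2, −78 °C
Reagents that add atoms: none
Why: Borohydride 1,2-reduction at low temperature separates the enal from the much less electrophilic methyl ketone by rate, so only C11 is reduced.

Step 4
Reactants: 6 (5R,7E)-9-hydroxy-8-methyl-5-(prop-1-en-2-yl)non-7-en-2-one
Product: 7 (5R,7E)-9-bromo-8-methyl-5-(prop-1-en-2-yl)non-7-en-2-one
Conditions: CBr4, PPh3, CH2Cl2, 0 °C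
Reagents that add atoms: tetrabromomethane, BrC(Br)(Br)Br
Why: Appel bromination converts the primary allylic alcohol into the bromide under neutral conditions without allylic transposition and without touching the ketone.

Step 5
Reactants: 7 (5R,7E)-9-bromo-8-methyl-5-(prop-1-en-2-yl)non-7-en-2-one
Product: 8 (5R,7E)-8-methyl-5-(prop-1-en-2-yl)undeca-7,10-dien-2-one
Conditions: Bu3SnCH=CH2, Pd2(dba)3 (2.5 mol%), P(2-furyl)3 (10 mol%), THF, 50 °C
Reagents that add atoms: tributyl(vinyl)stannane, C=C[Sn](CCCC)(CCCC)CCCC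
Why: Stille allyl–vinyl coupling through a zerovalent-palladium-derived π-allyl complex delivers the vinyl group to the unhindered primary terminus (C11) with retention of the E-trisubstituted alkene, giving the skipped diene and supplying C10.

Step 6
Reactants: 9 (3S)-3,7-dimethylocta-1,6-dien-3-ol ((S)-(+)-linalool)
Product: 12 (5S)-5-ethenyl-5-methyloxolan-2-ol (anomer mixture), via secondary ozonide 10 (not isolated), via open-chain hydroxy aldehyde 11 (not isolated)
Conditions: O3, CH2Cl2, −78 °C, Sudan Red 7B endpoint; then Me2S, −78 °C to rt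
Reagents that add atoms: ozone, [O-][O+]=O
Why: Chemoselective ozonolysis cleaves the electron-rich trisubstituted alkene much faster than the vinyl group, and the resulting γ-hydroxy aldehyde (C5) closes to the lactol with the chiral-pool C8 stereocentre unchanged.

Step 7
Reactants: 8 (5R,7E)-8-methyl-5-(prop-1-en-2-yl)undeca-7,10-dien-2-one; 12 (5S)-5-ethenyl-5-methyloxolan-2-ol
Product: 13 (5S)-5-methyl-5-[(1E,4E,7R)-4-methyl-10-oxo-7-(prop-1-en-2-yl)undeca-1,4-dien-1-yl]oxolan-2-ol
Conditions: second-generation Hoveyda–Grubbs catalyst RuCl2(SIMes)(=CH-C6H4-2-O-i-Pr) (10 mol%), 1,4-benzoquinone (20 mol%), 12 (3 equiv), CH2Cl2, 40 °C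
Reagents that add atoms: none
Why: Olefin cross-metathesis between the unhindered terminal alkene of 8 and the hindered vinyl group of 12 (used in excess) is selective for the cross product and gives the E-C9=C10 alkene because of the adjacent quaternary carbon, while benzoquinone suppresses isomerisation of the skipped diene and the isopropenyl and trisubstituted alkenes stay out of the reaction.

Step 8
Reactants: 13 (5S)-5-methyl-5-[(1E,4E,7R)-4-methyl-10-oxo-7-(prop-1-en-2-yl)undeca-1,4-dien-1-yl]oxolan-2-ol
Product: 15 (1R,4R,8S,9E,12E)-4,8-dihydroxy-4,8,12-trimethyl-1-(prop-1-en-2-yl)cyclotetradeca-9,12-dien-5-one, via open-chain keto aldehyde 14 (not isolated)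
Conditions: cis-2-(pentafluorophenyl)-5a,10b-dihydro-4H,6H-indeno[2,1-b][1,2,4]triazolo[4,3-d][1,4]oxazin-2-ium tetrafluoroborate (20 mol%; whichever enantiomer gives 15), i-Pr2NEt (20 mol%), degassed toluene, 60 °C, 13 added by syringe pump over 12 h to 2 mM final concentration
Reagents that add atoms: none
Why: Proposed new method: the lactol opens reversibly to aldehyde 14, the triazolylidene adds to C5 and proton transfer gives a nucleophilic enaminol (acyl-anion equivalent) that attacks the C4 methyl ketone through a hydrogen-bonded five-centre transition state before the carbene is released, so two carbonyl carbons are joined, the 14-membered ring closes and the C4 tertiary carbinol is set by the chiral carbene (one enaminol face shielded by the indane) together with the two E-alkenes that pre-organise the chain; the closest known reaction is the enantioselective carbene-catalysed intramolecular aldehyde–ketone crossed benzoin that closes five- and six-membered α-ketols, and the new element is the ring size, addressed by high dilution, by the lactol acting as a slow-release reservoir of aldehyde and by the reversibility of the competing intermolecular aldehyde homo-benzoin under the same catalyst.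

Step 9
Reactants: 15 (1R,4R,8S,9E,12E)-4,8-dihydroxy-4,8,12-trimethyl-1-(prop-1-en-2-yl)cyclotetradeca-9,12-dien-5-one
Product: 16 (1R,4R,5R,8S,9E,12E)-4,8,12-trimethyl-1-(prop-1-en-2-yl)cyclotetradeca-9,12-diene-4,5,8-triol
Conditions: (S)-1-methyl-3,3-diphenyltetrahydro-1H,3H-pyrrolo[1,2-c][1,3,2]oxazaborole (0.5 equiv), catecholborane (4 equiv), toluene/CH2Cl2, −78 to −40 °C; then MeOH, 1 M NaOH
Reagents that add atoms: none
Why: Corey–Bakshi–Shibata reduction treats the fully substituted C4 as the large and the C6 methylene as the small ketone substituent, so the (S)-oxazaborolidine delivers hydride to give (5R) (the same sense as acetophenone to (R)-1-phenylethanol), and catecholborane leaves the three alkenes untouched at this temperature.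

Step 10
Reactants: 16 (1R,4R,5R,8S,9E,12E)-4,8,12-trimethyl-1-(prop-1-en-2-yl)cyclotetradeca-9,12-diene-4,5,8-triol
Product: 17 (1R,4R,5R,8S,9E,12S,13S)-12,13-epoxy-4,8,12-trimethyl-1-(prop-1-en-2-yl)cyclotetradec-9-ene-4,5,8-triol
Conditions: 1,2:4,5-di-O-isopropylidene-β-L-erythro-2,3-hexodiulo-2,6-pyranose (L-fructose-derived Shi ketone, 0.3 equiv), KHSO5 (as Oxone, 2KHSO5·KHSO4·K2SO4, 1.4 equiv), K2CO3, n-Bu4NHSO4, MeCN/dimethoxymethane/aqueous Na2B4O7 buffer (pH 10.5), 0 °C
Reagents that add atoms: potassium peroxymonosulfate, [K+].[O-]S(=O)(=O)OO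
Why: Shi asymmetric epoxidation (chiral dioxirane, spiro transition state) picks the most electron-rich E-trisubstituted C12=C13 alkene over the hindered, inductively deactivated C9=C10 alkene and the 1,1-disubstituted isopropenyl group, and the L-fructose-derived ketone gives the (12S,13S) oxirane, the mirror image of the (R,R) sense known for the D-fructose-derived ketone on E-alkenes.

Step 11
Reactants: 17 (1R,4R,5R,8S,9E,12S,13S)-12,13-epoxy-4,8,12-trimethyl-1-(prop-1-en-2-yl)cyclotetradec-9-ene-4,5,8-triol
Product: 18 (1R,4R,5R,8S,9E,12S,13S)-12,13-epoxy-4,8-dihydroxy-4,8,12-trimethyl-1-(prop-1-en-2-yl)cyclotetradec-9-en-5-yl acetate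
Conditions: Ac2O (1.5 equiv), pyridine, 4-(dimethylamino)pyridine (10 mol%), CH2Cl2, 0 °C to rt
Reagents that add atoms: acetic anhydride, CC(=O)OC(C)=O
Why: Nucleophile-catalysed acylation esterifies the only secondary hydroxyl (C5) while the two tertiary hydroxyls and the epoxide do not react under these conditions.

Step 12
Reactants: 18 (1R,4R,5R,8S,9E,12S,13S)-12,13-epoxy-4,8-dihydroxy-4,8,12-trimethyl-1-(prop-1-en-2-yl)cyclotetradec-9-en-5-yl acetate
Product: 19 (1R,4R,5R,8S,9E,12S,13S)-12,13-epoxy-4,8-dihydroxy-1-(3-hydroxyprop-1-en-2-yl)-4,8,12-trimethylcyclotetradec-9-en-5-yl acetate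
Conditions: SeO2 (0.5 equiv), t-BuOOH (3 equiv, anhydrous in decane), CH2Cl2, 0 °C to rt
Reagents that add atoms: selenium dioxide (transfers O), O=[Se]=O; tert-butyl hydroperoxide (terminal O source), CC(C)(C)OO
Why: Selenium dioxide allylic oxidation (ene reaction then [2,3]-sigmatropic shift) hydroxylates the methyl group of the isopropenyl unit, the only remaining alkene with a reactive allylic C–H (C12=C13 is already an epoxide and the 1,2-disubstituted C9=C10 alkene is much slower), and any over-oxidised enal converges in step 13.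

Step 13
Reactants: 19 (1R,4R,5R,8S,9E,12S,13S)-12,13-epoxy-4,8-dihydroxy-1-(3-hydroxyprop-1-en-2-yl)-4,8,12-trimethylcyclotetradec-9-en-5-yl acetate
Product: 22 methyl 2-[(1R,4R,5R,8S,9E,12S,13S)-5-acetoxy-12,13-epoxy-4,8-dihydroxy-4,8,12-trimethylcyclotetradec-9-en-1-yl]prop-2-enoate (CNP0191723.1), via enal 20 (not isolated), via carboxylic acid 21 (not isolated)
Conditions: 2,2,6,6-tetramethylpiperidin-1-oxyl (10 mol%), NaClO2 (2.5 equiv), NaOCl (5 mol%), MeCN/phosphate buffer pH 6.7, 35 °C; then MeI, KHCO3, DMF, rt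
Reagents that add atoms: sodium chlorite, [Na+].[O-]Cl=O; iodomethane, CI
Why: Oxoammonium/chlorite oxidation takes the primary allylic alcohol through the enal to the acrylic acid at near-neutral pH (acetate, epoxide and tertiary alcohols survive), and carboxylate O-alkylation with iodomethane under weak base gives the methyl ester without moving the exocyclic alkene into conjugation with C1.

## Compound list

1 | (4R)-1-methyl-4-(prop-1-en-2-yl)-7-oxabicyclo[4.1.0]heptane ((+)-limonene oxide, cis/trans mixture) | C=C(C)[C@@H]1CCC2(C)OC2C1 | starting material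
2 | (4R)-1-methyl-4-(prop-1-en-2-yl)cyclohexane-1,2-diol (diastereomer mixture, not isolated) | C=C(C)[C@@H]1CCC(C)(O)C(O)C1 | intermediate
3 | (3R)-6-oxo-3-(prop-1-en-2-yl)heptanal | O=CC[C@@H](CCC(C)=O)C(C)=C | intermediate
4 | 2-(triphenyl-λ5-phosphanylidene)propanal | CC(C=O)=P(c1ccccc1)(c1ccccc1)c1ccccc1 | starting material
5 | (2E,5R)-2-methyl-8-oxo-5-(prop-1-en-2-yl)non-2-enal | O=C/C(C)=C/C[C@@H](CCC(C)=O)C(C)=C | intermediate
6 | (5R,7E)-9-hydroxy-8-methyl-5-(prop-1-en-2-yl)non-7-en-2-one | OC/C(C)=C/C[C@@H](CCC(C)=O)C(C)=C | intermediate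
7 | (5R,7E)-9-bromo-8-methyl-5-(prop-1-en-2-yl)non-7-en-2-one | BrC/C(C)=C/C[C@@H](CCC(C)=O)C(C)=C | intermediate
8 | (5R,7E)-8-methyl-5-(prop-1-en-2-yl)undeca-7,10-dien-2-one | C=CC/C(C)=C/C[C@@H](CCC(C)=O)C(C)=C | intermediate
9 | (3S)-3,7-dimethylocta-1,6-dien-3-ol ((S)-(+)-linalool) | CC(C)=CCC[C@](C)(O)C=C | starting material
10 | 5-[(3S)-3-hydroxy-3-methylpent-4-en-1-yl]-3,3-dimethyl-1,2,4-trioxolane (not isolated) | CC1(C)OOC(CC[C@](C)(O)C=C)O1 | intermediate
11 | (4S)-4-hydroxy-4-methylhex-5-enal (not isolated) | O=CCC[C@](C)(O)C=C | intermediate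
12 | (5S)-5-ethenyl-5-methyloxolan-2-ol (anomer mixture) | C=C[C@]1(C)CCC(O)O1 | intermediate
13 | (5S)-5-methyl-5-[(1E,4E,7R)-4-methyl-10-oxo-7-(prop-1-en-2-yl)undeca-1,4-dien-1-yl]oxolan-2-ol (anomer mixture) | OC1CC[C@@](C)(/C=C/C/C(C)=C/C[C@@H](CCC(C)=O)C(C)=C)O1 | intermediate
14 | (4S,5E,8E,11R)-4-hydroxy-4,8-dimethyl-14-oxo-11-(prop-1-en-2-yl)pentadeca-5,8-dienal (not isolated) | O=CCC[C@](C)(O)/C=C/C/C(C)=C/C[C@@H](CCC(C)=O)C(C)=C | intermediate
15 | (1R,4R,8S,9E,12E)-4,8-dihydroxy-4,8,12-trimethyl-1-(prop-1-en-2-yl)cyclotetradeca-9,12-dien-5-one | C=C(C)[C@@H]1CC[C@@](C)(O)C(=O)CC[C@](C)(O)/C=C/C/C(C)=C/C1 | intermediate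
16 | (1R,4R,5R,8S,9E,12E)-4,8,12-trimethyl-1-(prop-1-en-2-yl)cyclotetradeca-9,12-diene-4,5,8-triol | C=C(C)[C@@H]1CC[C@@](C)(O)[C@H](O)CC[C@](C)(O)/C=C/C/C(C)=C/C1 | intermediate
17 | (1R,4R,5R,8S,9E,12S,13S)-12,13-epoxy-4,8,12-trimethyl-1-(prop-1-en-2-yl)cyclotetradec-9-ene-4,5,8-triol | C=C(C)[C@@H]1CC[C@@](C)(O)[C@H](O)CC[C@](C)(O)/C=C/C[C@]2(C)O[C@H]2C1 | intermediate
18 | (1R,4R,5R,8S,9E,12S,13S)-12,13-epoxy-4,8-dihydroxy-4,8,12-trimethyl-1-(prop-1-en-2-yl)cyclotetradec-9-en-5-yl acetate | C=C(C)[C@@H]1CC[C@@](C)(O)[C@H](OC(C)=O)CC[C@](C)(O)/C=C/C[C@]2(C)O[C@H]2C1 | intermediate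
19 | (1R,4R,5R,8S,9E,12S,13S)-12,13-epoxy-4,8-dihydroxy-1-(3-hydroxyprop-1-en-2-yl)-4,8,12-trimethylcyclotetradec-9-en-5-yl acetate | C=C(CO)[C@@H]1CC[C@@](C)(O)[C@H](OC(C)=O)CC[C@](C)(O)/C=C/C[C@]2(C)O[C@H]2C1 | intermediate
20 | 2-[(1R,4R,5R,8S,9E,12S,13S)-5-acetoxy-12,13-epoxy-4,8-dihydroxy-4,8,12-trimethylcyclotetradec-9-en-1-yl]prop-2-enal (not isolated) | C=C(C=O)[C@@H]1CC[C@@](C)(O)[C@H](OC(C)=O)CC[C@](C)(O)/C=C/C[C@]2(C)O[C@H]2C1 | intermediate
21 | 2-[(1R,4R,5R,8S,9E,12S,13S)-5-acetoxy-12,13-epoxy-4,8-dihydroxy-4,8,12-trimethylcyclotetradec-9-en-1-yl]prop-2-enoic acid (not isolated) | C=C(C(=O)O)[C@@H]1CC[C@@](C)(O)[C@H](OC(C)=O)CC[C@](C)(O)/C=C/C[C@]2(C)O[C@H]2C1 | intermediate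
22 | methyl 2-[(1R,4R,5R,8S,9E,12S,13S)-5-acetoxy-12,13-epoxy-4,8-dihydroxy-4,8,12-trimethylcyclotetradec-9-en-1-yl]prop-2-enoate (CNP0191723.1) | C=C(C(=O)OC)[C@@H]1CC[C@@](C)(O)[C@H](OC(C)=O)CC[C@](C)(O)/C=C/C[C@]2(C)O[C@H]2C1 | target

## Step count and risk

Total step count: 13. Longest linear sequence: 12 steps (steps 1–5 and 7–13, from 1); step 6 is the one-step side branch from 9.

The three steps most likely to fail, in order of risk:

Step 8 (carbene-catalysed macrocyclisation). The 14-membered crossed benzoin onto an unactivated methyl ketone has no direct precedent; it may stall at oligomeric acyloins or give poor control at C4. The fallback sets out from 13 and comes back at 16. Compound 13 is added slowly to SmI2 (divalent samarium, 4 equiv) and HMPA in THF at 1 mM, −78 °C to rt. The ketyl radical anion formed from the opened lactol aldehyde adds to the C4 ketone in an intramolecular pinacol-type reductive coupling. This closes the ring and gives the C4/C5 diol directly, so step 9 is bypassed as well; the (4R,5R) isomer 16 is separated from its diastereomers by chromatography. Ketyl-type reductive carbonyl couplings have closed 14-membered cembranoid diols before. New compounds on this detour: none, F0.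

Step 12 (late allylic oxidation). Selenium dioxide may attack the C1 methine instead of the methyl group, or its acidity may open the trisubstituted epoxide or transpose the C8 allylic alcohol. The fallback sets out from 18 and comes back at 20. Ene-type chlorination with HOCl generated from Ca(OCl)2 and solid CO2 in CH2Cl2/H2O at 0 °C shifts the isopropenyl double bond and gives the allylic chloride F3. N-Methylmorpholine N-oxide with catalytic NaI in MeCN at rt (N-oxide oxidation of the allylic halide, Kornblum type) then gives enal 20. Compound 20 is taken through the chlorite stage (here with NaH2PO4 and 2-methylbut-2-ene in place of the nitroxyl) and the iodomethane stage of step 13 to 22.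

Step 9 (C5 configuration). The free α-hydroxyl and the macrocyclic conformation may override the oxazaborolidine and give the (5S) epimer or a mixture. The fallback sets out from 15 and comes back at 16, replacing catalyst control by substrate control. 1-(Trimethylsilyl)imidazole in CH2Cl2 at rt caps both tertiary hydroxyls to give the bis(trimethylsilyl) ether F1. LiBH(s-Bu)3 in THF at −78 °C then reduces the ketone under polar Felkin–Anh control (C4–OSi bond anti to the incoming hydride, which passes the C4 methyl group), giving the 4,5-syn silyl-protected C5 alcohol F2. Citric acid in MeOH at rt removes both silyl groups to give 16.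

Further compounds

F0 | step 8 | none | none
F1 | step 9 | (1R,4R,8S,9E,12E)-4,8,12-trimethyl-1-(prop-1-en-2-yl)-4,8-bis(trimethylsilyloxy)cyclotetradeca-9,12-dien-5-one | C=C(C)[C@@H]1CC[C@@](C)(O[Si](C)(C)C)C(=O)CC[C@](C)(O[Si](C)(C)C)/C=C/C/C(C)=C/C1
F2 | step 9 | (1R,4R,5R,8S,9E,12E)-4,8,12-trimethyl-1-(prop-1-en-2-yl)-4,8-bis(trimethylsilyloxy)cyclotetradeca-9,12-dien-5-ol | C=C(C)[C@@H]1CC[C@@](C)(O[Si](C)(C)C)[C@H](O)CC[C@](C)(O[Si](C)(C)C)/C=C/C/C(C)=C/C1
F3 | step 12 | (1R,4R,5R,8S,9E,12S,13S)-1-(3-chloroprop-1-en-2-yl)-12,13-epoxy-4,8-dihydroxy-4,8,12-trimethylcyclotetradec-9-en-5-yl acetate | C=C(CCl)[C@@H]1CC[C@@](C)(O)[C@H](OC(C)=O)CC[C@](C)(O)/C=C/C[C@]2(C)O[C@H]2C1
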